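**Plan**

1. Numbering used below: ring B = C5 (=C, carries the side chain), C6 (CH–O-angeloyl), C7 (ring-fusion CH), C8 (lactone CH–O), C9 (CH2), C10 (=C–C14H2OH); lactone C11 (α-C), C12 (C=O), C13 (=CH2); side chain C4 (CHCH3) to C1 (CH2OH).
2. Retrosynthesis: late cuts are the two O–aryl protecting bonds, the angelate C6–O bond, C11=C13 and the lactone C8–O bond (back to a C8 ketone with a CO2Me helper on C9). The cyclohexene is then opened at C9–C10 together with C14–O. Earlier cuts are C8–C9 (ester enolate + lactone), C5–C10 (acetylide + ketone), C6–C7 (aldol) and C5=CH2 (aldehyde methylenation).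
3. Enabling feature: C10 bears an allylic oxygen (C14) and sits between the ring CH2 C9 and the fully substituted C5, and C9 is α to the carbinol C8. C5–C10–C14 is therefore an allyl dication equivalent (tertiary propargylic C5–O plus C10≡C14) and C8–C9 a β-keto ester; the two are tied together beforehand through the enol oxygen as a 2-alkylidene-5-ethynyloxolane (ring O–C5–C6–C7–C8).
4. Forward: (S)-citronellal → 2-methylene aldehyde → aldol → double ozonolysis (C5 ketone, C1 alcohol) → ethynyl γ-lactone (temporary oxolane) → alkylideneoxolane → palladium-catalysed rearrangement to ring B carrying C14–OAr → loss of the helper ester, C8 reduction, cis-lactone, α-methylene, angelate, removal of the aryl groups.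
5. Stereochemistry: C4 from (S)-citronellal; C6 and C7 from an Evans syn-aldol with the (S)-4-benzyl-oxazolidinone; C8 from bulky-hydride reduction cis to the C7 substituent; the Z-alkene from angelic acid; the temporary C5 centre is erased in the key step.

Key step: step 10

Remark: C5 of 14–17 is drawn as the Felkin–Anh epimer and 17 as the Z enol ether; the other isomers should give the same 18, and (S)-citronellal of high enantiomeric purity is assumed.

**Route**

Step 1
Reactants: 1 mono-tert-butyl succinate; 2 (S)-4-benzyl-1,3-oxazolidin-2-one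
Product: 4 tert-butyl 4-[(4S)-4-benzyl-2-oxo-1,3-oxazolidin-3-yl]-4-oxobutanoate, via mixed pivalic anhydride 3 (not isolated)
Conditions: t-BuCOCl, Et3N, THF, −20 °C; then LiCl, 2, −20 to 23 °C
Reagents that add atoms: none
Why: N-acylation of the oxazolidinone by a mixed pivalic anhydride is a standard imide synthesis that does not touch the hindered tert-butyl ester or the auxiliary stereocentre.

Step 2
Reactants: 5 (S)-citronellal
Product: 6 (3S)-3,7-dimethyl-2-methylideneoct-6-enal
Conditions: 37% aq. CH2O, pyrrolidine (10 mol%), propionic acid (10 mol%), i-PrOH, 45 °C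
Reagents that add atoms: formaldehyde, C=O
Why: Amine/acid-catalysed Mannich condensation–elimination (α-methylenation of an aldehyde) installs C5=CH2, the later C5 carbonyl; C4 is β to the aldehyde and cannot epimerize.

Step 3
Reactants: 4 imide; 6 (3S)-3,7-dimethyl-2-methylideneoct-6-enal
Product: 8 tert-butyl (3S,4S,6S)-3-{[(4S)-4-benzyl-2-oxo-1,3-oxazolidin-3-yl]carbonyl}-4-hydroxy-6,10-dimethyl-5-methylideneundec-9-enoate (syn-aldol adduct), via dibutylboron enolate 7 (not isolated)
Conditions: Bu2BOTf, i-Pr2NEt, CH2Cl2, −78 to 0 °C; 6, −78 to 0 °C; then pH 7 buffer, MeOH, 30% H2O2, 0 °C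
Reagents that add atoms: none
Why: Evans syn-aldol reaction: the Z boron enolate reacts through a Zimmerman–Traxler chair on the face away from the benzyl group, setting C7 and C6 (syn) under reagent control that overrides the remote C4 centre.

Step 4
Reactants: 8 syn-aldol adduct
Product: 9 C6 tert-butyldimethylsilyl ether of 8
Conditions: TBSOTf, 2,6-lutidine, CH2Cl2, −78 to 0 °C
Reagents that add atoms: tert-butyldimethylsilyl triflate, CC(C)(C)[Si](C)(C)OS(=O)(=O)C(F)(F)F
Why: Silylation with a silyl triflate and a hindered base protects the aldol hydroxyl without retro-aldol cleavage and keeps C6–O masked until the angelate is introduced.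

Step 5
Reactants: 9 silyl ether
Product: 11 keto aldehyde (C5 ketone and C1 aldehyde; imide, C6–OTBS, tert-butyl ester unchanged), via bis-ozonide 10 (not isolated)
Conditions: O3, CH2Cl2, −78 °C; then PPh3, −78 to 23 °C
Reagents that add atoms: ozone, [O-][O+]=O
Why: Ozonolysis with reductive work-up cleaves both alkenes at once (1,1-disubstituted alkene to the C5 ketone, prenyl terminus to the C1 aldehyde) under neutral conditions that leave the α-centres C4 and C6 untouched.

Step 6
Reactants: 11 keto aldehyde
Product: 12 keto alcohol (C1–OH)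
Conditions: NaBH(OAc)3, AcOH (cat.), 1,2-dichloroethane, 23 °C
Reagents that add atoms: none
Why: Chemoselective hydride reduction: NaBH(OAc)3 reduces aldehydes but not hindered ketones, imides or esters, so only C1 is reduced.

Step 7
Reactants: 12 keto alcohol
Product: 13 C1 4-methoxyphenyl ether of 12
Conditions: 4-methoxyphenol, PPh3, DIAD, THF, 0 to 23 °C
Reagents that add atoms: 4-methoxyphenol, COc1ccc(O)cc1
Why: Mitsunobu etherification of the primary alcohol gives a robust aryl ether that should survive all later steps and is removed oxidatively at the end.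

Step 8
Reactants: 13 keto aryl ether
Product: 15 ethynyl γ-lactone (oxolan-2-one ring O–C5–C6–C7–C8; C5 carries ethynyl and the side chain; C6–OTBS; C7–CH2CO2t-Bu), via hydroxy imide 14 (not isolated)
Conditions: HC≡CMgBr, CeCl3, THF, −78 °C; sat. NH4Cl; then DBU (cat.), CH2Cl2, 23 °C
Reagents that add atoms: ethynylmagnesium bromide, C#C[Mg]Br
Why: CeCl3-promoted 1,2-addition of the acetylide suppresses enolization of the doubly α-branched ketone and attack on the imide, polar Felkin–Anh control by C6–OTBS sets the temporary C5 centre (erased in step 10), and base-catalysed lactonization of the tertiary alcohol onto the activated imide releases the auxiliary.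

Step 9
Reactants: 15 ethynyl γ-lactone
Product: 17 methyl (Z)-(5-ethynyloxolan-2-ylidene)acetate (enol ether oxygen between C5 and C8; other substituents as in 15), via hydroxy keto ester 16 (not isolated)
Conditions: MeOAc, LiN(i-Pr)2, THF, −78 °C; 15, −78 °C; AcOH; then PPTS (cat.), 4 Å MS, benzene, 50 °C
Reagents that add atoms: methyl acetate (as its lithium enolate), COC(C)=O
Why: Claisen-type addition of an ester enolate to the γ-lactone stops at the hemiketal stage, and acid-catalysed dehydration gives the ester-conjugated exocyclic enol ether, i.e. the β-keto ester tied to C5 through its own enol oxygen; the hindered tert-butyl ester is not attacked and no stereocentre is affected.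

Step 10
Reactants: 17 alkylidene-ethynyloxolane
Product: 18 ring B enol ester (methyl 2-hydroxycyclohexa-1,3-diene-1-carboxylate: C8 enol, C9–CO2Me, C5=C10, C14–O-4-methoxyphenyl, C6–OTBS, C7–CH2CO2t-Bu)
Conditions: Pd2(dba)3·CHCl3 (2.5 mol%), 1,1'-bis(diphenylphosphino)ferrocene (6 mol%), 4-methoxyphenol (1.5 equiv), 1,4-dioxane, 80 °C
Reagents that add atoms: 4-methoxyphenol, COc1ccc(O)cc1
Why: Proposed new method: zerovalent palladium should ionize the tertiary propargylic C5–O bond of 17, whose leaving group is the ester-stabilized enolate itself, to an allenyl/η3-propargyl palladium cation that carries its own soft nucleophile; the enolate carbon C9 then adds to the central carbon C10, the resulting palladacyclobutene is protonated by the phenol to a π-allyl complex, and phenoxide attacks the CH2 terminus C14, so that one operation makes the C9–C10 bond, the tetrasubstituted C5=C10 alkene and the C14–O bond. The closest known reaction types are the palladium-catalysed 1,3 oxygen-to-carbon shift of 5-vinyl-2-alkylideneoxolanes to carbocycles and the twofold substitution of propargylic carbonates by a β-keto ester carbon (central carbon) and an oxygen nucleophile (terminus); new is the ethynyl-for-vinyl change that moves the C–C bond to the central carbon and enlarges the ring by one atom. The cyclohexene ring B closes by attack on the central carbon of the η3-propargyl unit, endo with respect to its C5–C10 bond and exo with respect to C10–C14 (six-membered, atoms C9–C8–C7–C6–C5–C10), while the oxolane opens. No stereocentre is created: C5 becomes sp2 (both C5 epimers and both enol ether isomers converge), C9 ends in an enol, and C6 and C7 are spectators. The step needs C- over O-alkylation and attack at C10 rather than at the propargylic carbon C5, which the soft enolate, the chelating diphosphine and the fully substituted C5 should secure, and capture of the π-allyl at C14 rather than C5, which sterics secure. Two escape routes are closed by the ring system itself: capture by the enol oxygen would need a bridgehead alkene in an oxabicyclo[3.2.1]octene, and the thermal [3,3] shift of the propargyl vinyl ether would need a seven-membered cyclic allene.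

Step 11
Reactants: 18 ring B enol ester
Product: 19 cyclohex-3-enone (C8 ketone, C9H2, C5=C10)
Conditions: LiCl, H2O, DMSO, 130 °C
Reagents that add atoms: none
Why: Krapcho dealkoxycarbonylation removes the helper ester from C9; the dienolate is protonated kinetically at C9 to give the β,γ-unsaturated ketone, and the simple tert-butyl ester is inert.

Step 12
Reactants: 19 cyclohexenone
Product: 20 (8R)-cis-hydroxy ester (C8–OH cis to C7–CH2CO2t-Bu)
Conditions: LiBH(s-Bu)3, THF, −78 °C; sat. NH4Cl
Reagents that add atoms: none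
Why: Bulky-hydride reduction: attack from the less hindered equatorial direction, anti to the C7 substituent, gives the axial alcohol cis to C7–CH2CO2t-Bu and so sets C8.

Step 13
Reactants: 20 cis-hydroxy ester
Product: 21 cis-fused γ-lactone (C8–O–C12; C6–OTBS)
Conditions: TsOH·H2O (cat.), toluene, 60 °C
Reagents that add atoms: none
Why: Acid-catalysed lactonization of a γ-hydroxy tert-butyl ester (loss of isobutene) closes the cis-fused lactone; C6–O is silylated, so only the C8 oxygen can lactonize.

Step 14
Reactants: 21 cis-fused lactone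
Product: 24 α-methylene lactone (C11=C13; C6–OTBS), via Mannich base 22 (not isolated), via trimethylammonium iodide 23 (not isolated)
Conditions: LiN(i-Pr)2, THF, −78 °C; CH2=NMe2+ I−, −78 to 23 °C; then MeI, MeOH; then sat. NaHCO3, CH2Cl2
Reagents that add atoms: N,N-dimethylmethyleneiminium iodide (Eschenmoser's salt), C=[N+](C)C.[I-]
Why: α-Methylenation of a lactone through its lithium enolate, Mannich reaction with Eschenmoser's salt, N-methylation and Hofmann-type elimination; the C11 configuration of 22 is lost on elimination.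

Step 15
Reactants: 24 α-methylene lactone
Product: 25 C6 alcohol
Conditions: HF·pyridine, pyridine, THF, 0 to 23 °C
Reagents that add atoms: none
Why: Buffered fluoride desilylation removes the only silyl ether and spares the α-methylene lactone and both aryl ethers.

Step 16
Reactants: 25 C6 alcohol; 26 angelic acid
Product: 28 eriolangin bis(4-methoxyphenyl) ether, via mixed trichlorobenzoic anhydride 27 (not isolated)
Conditions: 26, 2,4,6-trichlorobenzoyl chloride, Et3N, toluene, 23 °C; then 25, toluene, 80 °C
Reagents that add atoms: none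
Why: Yamaguchi-type esterification through the preformed mixed anhydride, run without DMAP so that the Z (angelate) geometry is not isomerized to the tiglate; the C6 carbinol is acylated with retention.

Step 17
Reactants: 28 eriolangin bis(4-methoxyphenyl) ether
Product: 29 eriolangin
Conditions: (NH4)2Ce(NO3)6, MeCN/H2O (4:1), 0 °C
Reagents that add atoms: none
Why: Oxidative cleavage of both 4-methoxyphenyl ethers by tetravalent cerium (arene radical cation, water adds to the ring, benzoquinone is expelled) frees the two primary alcohols and should leave the angelate, the α-methylene lactone and the tetrasubstituted alkene untouched.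

**Compound list**

1 | mono-tert-butyl succinate (4-tert-butoxy-4-oxobutanoic acid) | OC(=O)CCC(=O)OC(C)(C)C | starting material
2 | (S)-4-benzyl-1,3-oxazolidin-2-one | O=C1N[C@@H](Cc2ccccc2)CO1 | starting material
3 | mixed anhydride of 1 and pivalic acid | CC(C)(C)C(=O)OC(=O)CCC(=O)OC(C)(C)C | intermediate (not isolated)
4 | tert-butyl 4-[(4S)-4-benzyl-2-oxo-1,3-oxazolidin-3-yl]-4-oxobutanoate | O=C(CCC(=O)OC(C)(C)C)N1[C@@H](Cc2ccccc2)COC1=O | intermediate
5 | (S)-citronellal [(3S)-3,7-dimethyloct-6-enal] | C[C@@H](CCC=C(C)C)CC=O | starting material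
6 | (3S)-3,7-dimethyl-2-methylideneoct-6-enal | O=CC(=C)[C@@H](C)CCC=C(C)C | intermediate
7 | di-n-butylboron (Z)-enolate of 4 | CCCCB(CCCC)O/C(=C\CC(=O)OC(C)(C)C)N1[C@@H](Cc2ccccc2)COC1=O | intermediate (not isolated)
8 | syn-aldol adduct, tert-butyl (3S,4S,6S)-3-{[(4S)-4-benzyl-2-oxo-1,3-oxazolidin-3-yl]carbonyl}-4-hydroxy-6,10-dimethyl-5-methylideneundec-9-enoate | O=C(N1[C@@H](Cc2ccccc2)COC1=O)[C@@H](CC(=O)OC(C)(C)C)[C@H](O)C(=C)[C@@H](C)CCC=C(C)C | intermediate
9 | C6 TBS ether of 8 | O=C(N1[C@@H](Cc2ccccc2)COC1=O)[C@@H](CC(=O)OC(C)(C)C)[C@H](O[Si](C)(C)C(C)(C)C)C(=C)[C@@H](C)CCC=C(C)C | intermediate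
10 | bis-ozonide of 9 (1,2,4-trioxolanes at C5 and C1; epimers at the ozonide carbons) | O=C(N1[C@@H](Cc2ccccc2)COC1=O)[C@@H](CC(=O)OC(C)(C)C)[C@H](O[Si](C)(C)C(C)(C)C)C1(OCOO1)[C@@H](C)CCC1OC(C)(C)OO1 | intermediate (not isolated)
11 | keto aldehyde (C5 ketone, C1 aldehyde) | O=C(N1[C@@H](Cc2ccccc2)COC1=O)[C@@H](CC(=O)OC(C)(C)C)[C@H](O[Si](C)(C)C(C)(C)C)C(=O)[C@@H](C)CCC=O | intermediate
12 | keto alcohol (C1–OH) | O=C(N1[C@@H](Cc2ccccc2)COC1=O)[C@@H](CC(=O)OC(C)(C)C)[C@H](O[Si](C)(C)C(C)(C)C)C(=O)[C@@H](C)CCCO | intermediate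
13 | C1 4-methoxyphenyl ether of 12 | O=C(N1[C@@H](Cc2ccccc2)COC1=O)[C@@H](CC(=O)OC(C)(C)C)[C@H](O[Si](C)(C)C(C)(C)C)C(=O)[C@@H](C)CCCOc1ccc(OC)cc1 | intermediate
14 | tertiary propargylic alcohol at C5 (hydroxy imide, Felkin–Anh epimer) | O=C(N1[C@@H](Cc2ccccc2)COC1=O)[C@@H](CC(=O)OC(C)(C)C)[C@H](O[Si](C)(C)C(C)(C)C)[C@](O)(C#C)[C@@H](C)CCCOc1ccc(OC)cc1 | intermediate (not isolated)
15 | ethynyl γ-lactone (ring O–C5–C6–C7–C8=O) | O=C1[C@@H](CC(=O)OC(C)(C)C)[C@H](O[Si](C)(C)C(C)(C)C)[C@](C#C)([C@@H](C)CCCOc2ccc(OC)cc2)O1 | intermediate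
16 | γ-hydroxy β-keto ester (open form of the cyclic hemiketal) | COC(=O)CC(=O)[C@@H](CC(=O)OC(C)(C)C)[C@H](O[Si](C)(C)C(C)(C)C)[C@](O)(C#C)[C@@H](C)CCCOc1ccc(OC)cc1 | intermediate (not isolated)
17 | methyl (Z)-(5-ethynyloxolan-2-ylidene)acetate (enol ether O between C5 and C8) | COC(=O)/C=C1\O[C@@](C#C)([C@@H](C)CCCOc2ccc(OC)cc2)[C@@H](O[Si](C)(C)C(C)(C)C)[C@@H]1CC(=O)OC(C)(C)C | intermediate
18 | ring B enol ester (C8 enol, C9–CO2Me, C5=C10, C14–O-aryl) | COC(=O)C1=C(O)[C@@H](CC(=O)OC(C)(C)C)[C@H](O[Si](C)(C)C(C)(C)C)C([C@@H](C)CCCOc2ccc(OC)cc2)=C1COc1ccc(OC)cc1 | intermediate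
19 | cyclohex-3-enone (C8 ketone, C9H2) | O=C1CC(COc2ccc(OC)cc2)=C([C@@H](C)CCCOc2ccc(OC)cc2)[C@@H](O[Si](C)(C)C(C)(C)C)[C@@H]1CC(=O)OC(C)(C)C | intermediate
20 | (8R)-cis-hydroxy ester | O[C@@H]1CC(COc2ccc(OC)cc2)=C([C@@H](C)CCCOc2ccc(OC)cc2)[C@@H](O[Si](C)(C)C(C)(C)C)[C@@H]1CC(=O)OC(C)(C)C | intermediate
21 | cis-fused γ-lactone (C8–O–C12), C6–OTBS | C1C(=O)O[C@@H]2CC(COc3ccc(OC)cc3)=C([C@@H](C)CCCOc3ccc(OC)cc3)[C@@H](O[Si](C)(C)C(C)(C)C)[C@H]12 | intermediate
22 | α-(dimethylaminomethyl) lactone (Mannich base, C11 substituent on the convex face) | CN(C)C[C@H]1C(=O)O[C@@H]2CC(COc3ccc(OC)cc3)=C([C@@H](C)CCCOc3ccc(OC)cc3)[C@@H](O[Si](C)(C)C(C)(C)C)[C@H]12 | intermediate (not isolated)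
23 | trimethylammonium iodide of 22 | C[N+](C)(C)C[C@H]1C(=O)O[C@@H]2CC(COc3ccc(OC)cc3)=C([C@@H](C)CCCOc3ccc(OC)cc3)[C@@H](O[Si](C)(C)C(C)(C)C)[C@H]12.[I-] | intermediate (not isolated)
24 | α-methylene lactone, C6–OTBS | C=C1C(=O)O[C@@H]2CC(COc3ccc(OC)cc3)=C([C@@H](C)CCCOc3ccc(OC)cc3)[C@@H](O[Si](C)(C)C(C)(C)C)[C@H]12 | intermediate
25 | C6 alcohol | C=C1C(=O)O[C@@H]2CC(COc3ccc(OC)cc3)=C([C@@H](C)CCCOc3ccc(OC)cc3)[C@@H](O)[C@H]12 | intermediate
26 | angelic acid [(Z)-2-methylbut-2-enoic acid] | OC(=O)/C(C)=C\C | starting material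
27 | mixed anhydride of angelic acid and 2,4,6-trichlorobenzoic acid | O=C(OC(=O)c1c(Cl)cc(Cl)cc1Cl)/C(C)=C\C | intermediate (not isolated)
28 | eriolangin bis(4-methoxyphenyl) ether | C=C1C(=O)O[C@@H]2CC(COc3ccc(OC)cc3)=C([C@@H](C)CCCOc3ccc(OC)cc3)[C@@H](OC(=O)/C(C)=C\C)[C@H]12 | intermediate
29 | eriolangin (4S,6S,7R,8R in the numbering above) | C=C1C(=O)O[C@@H]2CC(CO)=C([C@@H](C)CCCO)[C@@H](OC(=O)/C(C)=C\C)[C@H]12 | target

**Step count and risks**

Total step count: 17. Longest linear sequence: 16 steps (5 → 29, steps 2 to 17).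

Steps most likely to fail:

1. Step 10. After ionization the enolate may recombine at the propargylic carbon or through oxygen instead of attacking the central carbon, or the π-allyl intermediate may lose a β-hydrogen before phenoxide capture. The fallback makes the same C9–C10 bond by known chemistry, sets out from 15 and comes back at 19. Lactone 15 is opened with Me(MeO)NH·HCl/i-PrMgCl and the tertiary magnesium alkoxide is silylated in the same flask with TMSCl, giving the C5-trimethylsilyloxy Weinreb amide F1. LiCH2CO2Me converts it into the open-chain β-keto ester F2. Ph3PAuCl/AgOTf (CH2Cl2, 23 °C) closes ring B by a 6-exo-dig Conia-ene reaction to the exo-methylene enol ester F3 (C10=C14H2, C5–OTMS). Ph3SiOReO3-catalysed 1,3-transposition moves the silyloxy group from C5 to C14 and the alkene into the ring, giving the primary allylic silyl ether F4. Krapcho dealkoxycarbonylation (LiCl, H2O, DMSO) with loss of the silyl group gives the keto alcohol F5, and Mitsunobu etherification with 4-methoxyphenol returns to 19.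

2. Step 8. The acetylide may attack the imide carbonyl, or its basicity may epimerize the ketone α-centres C4 and C6. The fallback sets out from 13 and comes back at 15. LiOH/H2O2 removes the auxiliary first, giving the keto acid F6, whose carboxylate is inert to acetylides. TMSC≡CLi/CeCl3 (THF, −78 °C) then adds to the ketone, and acidic work-up lactonizes the γ-hydroxy acid to the silylalkynyl lactone F7. K2CO3/MeOH removes the alkynyl silyl group to give 15.

3. Step 16. Acylation of the hindered allylic C6 alcohol may be slow, and the activated angeloyl unit may isomerize from Z to E. The fallback sets out from 25 and comes back at 28, building the Z-alkene on the ester instead of transferring it. Alcohol 25 is esterified with 2-[bis(2,2,2-trifluoroethoxy)phosphoryl]propanoic acid (DCC, DMAP) to the phosphonate ester F8 (epimers at the phosphonate α-carbon). Still–Gennari olefination with acetaldehyde (KN(SiMe3)2, 18-crown-6, THF, −78 °C) then gives the Z-trisubstituted alkene of 28.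

**Further compounds**

F1 | step 10 | Weinreb amide with C5–OTMS (from opening of 15) | CON(C)C(=O)[C@@H](CC(=O)OC(C)(C)C)[C@H](O[Si](C)(C)C(C)(C)C)[C@](O[Si](C)(C)C)(C#C)[C@@H](C)CCCOc1ccc(OC)cc1
F2 | step 10 | open-chain β-keto ester with C5–OTMS | COC(=O)CC(=O)[C@@H](CC(=O)OC(C)(C)C)[C@H](O[Si](C)(C)C(C)(C)C)[C@](O[Si](C)(C)C)(C#C)[C@@H](C)CCCOc1ccc(OC)cc1
F3 | step 10 | Conia-ene product (enol ester, exocyclic C10=C14H2, C5–OTMS) | COC(=O)C1=C(O)[C@@H](CC(=O)OC(C)(C)C)[C@H](O[Si](C)(C)C(C)(C)C)[C@@](O[Si](C)(C)C)([C@@H](C)CCCOc2ccc(OC)cc2)C1=C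
F4 | step 10 | transposed primary allylic silyl ether (C5=C10, C14–OTMS) | COC(=O)C1=C(O)[C@@H](CC(=O)OC(C)(C)C)[C@H](O[Si](C)(C)C(C)(C)C)C([C@@H](C)CCCOc2ccc(OC)cc2)=C1CO[Si](C)(C)C
F5 | step 10 | keto alcohol (19 with C14–OH) | O=C1CC(CO)=C([C@@H](C)CCCOc2ccc(OC)cc2)[C@@H](O[Si](C)(C)C(C)(C)C)[C@@H]1CC(=O)OC(C)(C)C
F6 | step 8 | keto acid (C8 carboxylic acid, C5 ketone) | OC(=O)[C@@H](CC(=O)OC(C)(C)C)[C@H](O[Si](C)(C)C(C)(C)C)C(=O)[C@@H](C)CCCOc1ccc(OC)cc1
F7 | step 8 | (trimethylsilyl)ethynyl γ-lactone | O=C1[C@@H](CC(=O)OC(C)(C)C)[C@H](O[Si](C)(C)C(C)(C)C)[C@](C#C[Si](C)(C)C)([C@@H](C)CCCOc2ccc(OC)cc2)O1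
F8 | step 16 | C6 2-[bis(2,2,2-trifluoroethoxy)phosphoryl]propanoate of 25 | C=C1C(=O)O[C@@H]2CC(COc3ccc(OC)cc3)=C([C@@H](C)CCCOc3ccc(OC)cc3)[C@@H](OC(=O)C(C)P(=O)(OCC(F)(F)F)OCC(F)(F)F)[C@H]12
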